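**Plan**

- Retrosynthesis: cut the benzylic aryl ether bond C4(upper ring)–O–C6(lower ring). Both halves then reduce to one monomer, a cis-(3R,4R)-4-hydroxy-7-methoxy-3-methylisochroman-1-one oxygenated at C6 and C8, used once as the C4 electrophile and once as the O6 nucleophile.
- In the monomer, cut C4–C4a. C4a is ortho to C8a, which carries the lactone carbonyl C1, and C4 is a carbinol carbon next to C3–O2. An o-iodobenzoate of (R)-lactaldehyde therefore holds C4a and C4 in a 1,6 relation through the ester C1(=O)–O2–C3 that the target already contains.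
- Forward: arene functionalisation (steps 1–4), ester (5), aldehyde (6), closure of the lactone ring at C4a–C4 (7), redox correction at C4 (8–9), divergence into the two partners (10–11), ether coupling (12), deprotection (13).
- Stereochemistry: C3 of both halves comes from (S)-but-3-en-2-ol with Mitsunobu inversion. The cis C4 carbinol comes from bulky-hydride reduction of the 1,4-dione. The trans C4 ether of the upper half comes from Mitsunobu inversion of that cis alcohol by the C6 phenol of the lower half.

Key step: step 7

Remark: 2-methoxyresorcinol and (S)-but-3-en-2-ol are taken as commercial, and the C8 hydroxyl (hydrogen-bonded to the lactone carbonyl) is assumed to be much less reactive than the C6 hydroxyl in phenol alkylation.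

**Step 1**
Reactants: 1 2-methoxybenzene-1,3-diol
Product: 2 2-methoxy-1,3-bis(methoxymethoxy)benzene
Conditions: MOMCl, i-Pr2NEt, CH2Cl2, 0 °C to rt
Reagents that add atoms: chloromethyl methyl ether, COCCl
Why: O-alkylation of both phenols (MOM protection) gives base-stable acetals that later assist ortho-lithiation.

**Step 2**
Reactants: 2 2-methoxy-1,3-bis(methoxymethoxy)benzene
Product: 3 2-[4-methoxy-3,5-bis(methoxymethoxy)phenyl]-4,4,5,5-tetramethyl-1,3,2-dioxaborolane
Conditions: [Ir(OMe)(cod)]2 (cat.), dtbpy (cat.), B2pin2, THF, 80 °C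
Reagents that add atoms: bis(pinacolato)diboron, CC1(C)OB(OC1(C)C)B1OC(C)(C)C(C)(C)O1
Why: Iridium-catalysed aromatic C–H borylation is sterically controlled, and the C–H para to the methoxy group is the only one without an ortho substituent.

**Step 3**
Reactants: 3 2-[4-methoxy-3,5-bis(methoxymethoxy)phenyl]-4,4,5,5-tetramethyl-1,3,2-dioxaborolane
Product: 4 5-iodo-2-methoxy-1,3-bis(methoxymethoxy)benzene
Conditions: CuI (cat.), 1,10-phenanthroline (cat.), KI, MeOH/H2O, air, 80 °C
Reagents that add atoms: potassium iodide, [K+].[I-]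
Why: Copper-catalysed ipso-iododeboronation of the aryl boronate should exchange boron for iodine at the same carbon under non-acidic conditions that spare the MOM ethers.

**Step 4**
Reactants: 4 5-iodo-2-methoxy-1,3-bis(methoxymethoxy)benzene
Product: 6 6-iodo-3-methoxy-2,4-bis(methoxymethoxy)benzoic acid, via aryllithium 5 (not isolated)
Conditions: LDA, THF, −78 °C; CO2; then cold dilute HCl to pH 3
Reagents that add atoms: carbon dioxide, O=C=O
Why: Directed ortho-metalation with a non-nucleophilic amide base removes the C–H flanked by iodine and OMOM (two equivalent sites, no I/Li exchange), and carboxylation of the aryllithium places CO2H between them.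

**Step 5**
Reactants: 6 6-iodo-3-methoxy-2,4-bis(methoxymethoxy)benzoic acid; 7 (S)-but-3-en-2-ol
Product: 8 (R)-but-3-en-2-yl 6-iodo-3-methoxy-2,4-bis(methoxymethoxy)benzoate
Conditions: PPh3, DIAD, THF, 0 °C to rt
Reagents that add atoms: none
Why: Mitsunobu esterification, with the hindered but acidic benzoic acid as nucleophile, should proceed with inversion, so the (S)-alcohol delivers the (R) configuration needed at C3.

**Step 6**
Reactants: 8 (R)-but-3-en-2-yl 6-iodo-3-methoxy-2,4-bis(methoxymethoxy)benzoate
Product: 10 (R)-1-oxopropan-2-yl 6-iodo-3-methoxy-2,4-bis(methoxymethoxy)benzoate, via vicinal diol 9 (not isolated)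
Conditions: OsO4 (cat.), NaIO4, 2,6-lutidine, dioxane/H2O, rt; used crude
Reagents that add atoms: osmium tetroxide, O=[Os](=O)(=O)=O (oxygen carrier); sodium periodate, [Na+].[O-]I(=O)(=O)=O (terminal oxidant)
Why: Lemieux–Johnson cleavage (dihydroxylation, then periodate glycol cleavage) should unmask the α-acyloxy aldehyde under near-neutral conditions that leave C3, the aryl iodide and the MOM ethers untouched.

**Step 7**
Reactants: 10 (R)-1-oxopropan-2-yl 6-iodo-3-methoxy-2,4-bis(methoxymethoxy)benzoate
Product: 12 (3R)-4-hydroxy-7-methoxy-6,8-bis(methoxymethoxy)-3-methylisochroman-1-one (both C4 epimers), via arylchromium(III) species 11 (not isolated)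
Conditions: CrCl2 (excess), NiCl2 (cat.), degassed DMF, rt, high dilution; aqueous work-up
Reagents that add atoms: none
Why: Ni(0) formed in situ inserts into the C4a–I bond, the aryl group passes to chromium(III), and the arylchromium 11 adds to the tethered aldehyde carbon C4. The closest known reaction type is the intramolecular Nozaki–Hiyama–Kishi addition of aryl and alkenyl iodides to aldehydes. The only ring closed is the six-membered lactone ring (C4a–C8a–C1–O2–C3–C4), formed in the 6-exo-trig mode through the ester tether that stays in the target. The new stereocentre C4 is controlled by C3 (a Cornforth-type transition state, with the C4=O dipole opposed to the C3–O2 bond, is expected to favour the trans carbinol), but neither epimer is lost because C4 is reset in steps 8 and 9. The step needs chemoselectivity for the aldehyde over the benzoate, reaction at C4a only, and no epimerisation of the α-acyloxy centre C3; the non-basic, aldehyde-selective organochromium reagent and the single iodine ortho to the ester secure these. High dilution should favour ring closure over intermolecular addition.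

**Step 8**
Reactants: 12 (3R)-4-hydroxy-7-methoxy-6,8-bis(methoxymethoxy)-3-methylisochroman-1-one (both C4 epimers)
Product: 13 (R)-7-methoxy-6,8-bis(methoxymethoxy)-3-methylisochromane-1,4-dione
Conditions: Dess–Martin periodinane, NaHCO3, CH2Cl2, 0 °C to rt; used at once
Reagents that add atoms: none
Why: Buffered Dess–Martin oxidation of the secondary benzylic alcohol should converge both C4 epimers on one ketone without enolising C3.

**Step 9**
Reactants: 13 (R)-7-methoxy-6,8-bis(methoxymethoxy)-3-methylisochromane-1,4-dione
Product: 14 (3R,4R)-4-hydroxy-7-methoxy-6,8-bis(methoxymethoxy)-3-methylisochroman-1-one (cis)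
Conditions: L-Selectride, THF, −78 °C; AcOH quench at −78 °C
Reagents that add atoms: none
Why: Diastereoselective ketone reduction with a bulky trialkylborohydride should deliver hydride to C4 from the face opposite the C3 methyl group (in analogy to 2-alkyl-1-tetralones), giving the cis alcohol; the ketone reacts before the lactone at low temperature.

**Step 10**
Reactants: 14 (3R,4R)-4-hydroxy-7-methoxy-6,8-bis(methoxymethoxy)-3-methylisochroman-1-one
Product: 15 (3R,4R)-4-[(tert-butyldimethylsilyl)oxy]-7-methoxy-6,8-bis(methoxymethoxy)-3-methylisochroman-1-one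
Conditions: TBSOTf, 2,6-lutidine, CH2Cl2, −78 to 0 °C
Reagents that add atoms: tert-butyldimethylsilyl triflate, CC(C)(C)[Si](C)(C)OS(=O)(=O)C(F)(F)F
Why: Silylation of the hindered secondary alcohol with a silyl triflate and a hindered base masks the C4 hydroxyl of the future lower half so that it cannot be activated in step 12.

**Step 11**
Reactants: 15 (3R,4R)-4-[(tert-butyldimethylsilyl)oxy]-7-methoxy-6,8-bis(methoxymethoxy)-3-methylisochroman-1-one
Product: 16 (3R,4R)-4-[(tert-butyldimethylsilyl)oxy]-6,8-dihydroxy-7-methoxy-3-methylisochroman-1-one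
Conditions: ZnBr2, n-PrSH, CH2Cl2, 0 °C, short reaction time
Reagents that add atoms: none
Why: Lewis acid/thiol cleavage of aryl MOM ethers (the thiol captures the methoxymethyl cation) is fast and should spare the secondary silyl ether, the aryl methyl ether and the lactone.

**Step 12**
Reactants: 14 (3R,4R)-4-hydroxy-7-methoxy-6,8-bis(methoxymethoxy)-3-methylisochroman-1-one; 16 (3R,4R)-4-[(tert-butyldimethylsilyl)oxy]-6,8-dihydroxy-7-methoxy-3-methylisochroman-1-one
Product: 17 (3R,4S)-4-{[(3R,4R)-4-[(tert-butyldimethylsilyl)oxy]-8-hydroxy-7-methoxy-3-methyl-1-oxoisochroman-6-yl]oxy}-7-methoxy-6,8-bis(methoxymethoxy)-3-methylisochroman-1-one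
Conditions: PPh3, DIAD, THF, 0 °C to rt
Reagents that add atoms: none
Why: Mitsunobu etherification: the C6 phenol of 16 (para to the lactone carbonyl, the most acidic OH) displaces the activated C4 oxygen of 14 by SN2 with inversion, on the face anti to the C3 methyl, turning the cis-(4R) alcohol into the trans-(4S) aryl ether.

**Step 13**
Reactants: 17 protected dimer
Product: 18 (3R,4S)-4-{[(3R,4R)-4,8-dihydroxy-7-methoxy-3-methyl-1-oxoisochroman-6-yl]oxy}-6,8-dihydroxy-7-methoxy-3-methylisochroman-1-one (target)
Conditions: aq. HCl, MeOH/THF, rt to 40 °C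
Reagents that add atoms: none
Why: Acid-catalysed acetal exchange and desilylation should remove both MOM ethers and the TBS ether in one operation, under which the lactones, the aryl methyl ethers and the benzylic ether (its cation destabilised by the ortho lactone carbonyl) are expected to persist.

**Compound list**

1 | 2-methoxybenzene-1,3-diol (2-methoxyresorcinol) | COc1c(O)cccc1O | starting material
2 | 2-methoxy-1,3-bis(methoxymethoxy)benzene | COCOc1cccc(OCOC)c1OC | intermediate
3 | 2-[4-methoxy-3,5-bis(methoxymethoxy)phenyl]-4,4,5,5-tetramethyl-1,3,2-dioxaborolane | COCOc1cc(B2OC(C)(C)C(C)(C)O2)cc(OCOC)c1OC | intermediate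
4 | 5-iodo-2-methoxy-1,3-bis(methoxymethoxy)benzene | COCOc1cc(I)cc(OCOC)c1OC | intermediate
5 | [6-iodo-3-methoxy-2,4-bis(methoxymethoxy)phenyl]lithium | [Li]c1c(I)cc(OCOC)c(OC)c1OCOC | intermediate (not isolated)
6 | 6-iodo-3-methoxy-2,4-bis(methoxymethoxy)benzoic acid | OC(=O)c1c(I)cc(OCOC)c(OC)c1OCOC | intermediate
7 | (S)-but-3-en-2-ol | C[C@H](O)C=C | starting material
8 | (R)-but-3-en-2-yl 6-iodo-3-methoxy-2,4-bis(methoxymethoxy)benzoate | C[C@@H](OC(=O)c1c(I)cc(OCOC)c(OC)c1OCOC)C=C | intermediate
9 | (2R)-3,4-dihydroxybutan-2-yl 6-iodo-3-methoxy-2,4-bis(methoxymethoxy)benzoate (both epimers at the new carbinol) | C[C@@H](OC(=O)c1c(I)cc(OCOC)c(OC)c1OCOC)C(O)CO | intermediate (not isolated)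
10 | (R)-1-oxopropan-2-yl 6-iodo-3-methoxy-2,4-bis(methoxymethoxy)benzoate | C[C@@H](OC(=O)c1c(I)cc(OCOC)c(OC)c1OCOC)C=O | intermediate
11 | dichloro{3-methoxy-2,4-bis(methoxymethoxy)-6-... phenyl}chromium(III), the arylchromium formed from 10 at the former C–I carbon | C[C@@H](OC(=O)c1c([Cr](Cl)Cl)cc(OCOC)c(OC)c1OCOC)C=O | intermediate (not isolated)
12 | (3R)-4-hydroxy-7-methoxy-6,8-bis(methoxymethoxy)-3-methylisochroman-1-one, both C4 epimers | COCOc1cc2c(c(OCOC)c1OC)C(=O)O[C@H](C)C2O | intermediate
13 | (R)-7-methoxy-6,8-bis(methoxymethoxy)-3-methylisochromane-1,4-dione | COCOc1cc2c(c(OCOC)c1OC)C(=O)O[C@H](C)C2=O | intermediate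
14 | (3R,4R)-4-hydroxy-7-methoxy-6,8-bis(methoxymethoxy)-3-methylisochroman-1-one (cis) | COCOc1cc2c(c(OCOC)c1OC)C(=O)O[C@H](C)[C@@H]2O | intermediate
15 | (3R,4R)-4-[(tert-butyldimethylsilyl)oxy]-7-methoxy-6,8-bis(methoxymethoxy)-3-methylisochroman-1-one | COCOc1cc2c(c(OCOC)c1OC)C(=O)O[C@H](C)[C@@H]2O[Si](C)(C)C(C)(C)C | intermediate
16 | (3R,4R)-4-[(tert-butyldimethylsilyl)oxy]-6,8-dihydroxy-7-methoxy-3-methylisochroman-1-one | COc1c(O)cc2c(c1O)C(=O)O[C@H](C)[C@@H]2O[Si](C)(C)C(C)(C)C | intermediate
17 | (3R,4S)-4-{[(3R,4R)-4-[(tert-butyldimethylsilyl)oxy]-8-hydroxy-7-methoxy-3-methyl-1-oxoisochroman-6-yl]oxy}-7-methoxy-6,8-bis(methoxymethoxy)-3-methylisochroman-1-one | COc1c(OCOC)cc2c(c1OCOC)C(=O)O[C@H](C)[C@H]2Oc1cc2c(c(O)c1OC)C(=O)O[C@H](C)[C@@H]2O[Si](C)(C)C(C)(C)C | intermediate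
18 | (3R,4S)-4-{[(3R,4R)-4,8-dihydroxy-7-methoxy-3-methyl-1-oxoisochroman-6-yl]oxy}-6,8-dihydroxy-7-methoxy-3-methylisochroman-1-one | COc1c(O)cc2c(c1O)C(=O)O[C@H](C)[C@H]2Oc1cc2c(c(O)c1OC)C(=O)O[C@H](C)[C@@H]2O | target

**Totals**

Total step count: 13. Longest linear sequence: 13 steps (1 to 18 through 14 and 16; compound 14 is used a second time in step 12).

**Steps most likely to fail**

1. Step 7 (ring closure). What may go wrong: slow nickel insertion or aryl transfer at the hindered, electron-rich aryl iodide, ending in loss of iodine without C–C bond formation; intermolecular addition; hydration or epimerisation of the aldehyde before closure; acyl migration in the chromium alkoxide, contracting the lactone to a phthalide. The fallback closes the same ring at the ketone oxidation level by an anionic acylation. It sets out from 6. Ethyl (S)-lactate is converted with MeNH(OMe)·HCl and i-PrMgCl into (S)-2-hydroxy-N-methoxy-N-methylpropanamide F1. Mitsunobu esterification of 6 with this alcohol (PPh3, DIAD, inversion) gives (R)-1-[methoxy(methyl)amino]-1-oxopropan-2-yl 6-iodo-3-methoxy-2,4-bis(methoxymethoxy)benzoate F2. Iodine–magnesium exchange (i-PrMgCl·LiCl, THF, −40 °C) and attack of the arylmagnesium on the Weinreb amide (Parham-type cyclisation) should give, after a cold acidic quench, the dione 13, where the route is rejoined.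

2. Step 12 (ether coupling). What may go wrong: elimination across C3–C4 to the isocoumarin, ionisation at the benzylic C4 with loss of clean inversion, competing alkylation at O8, or low conversion at the hindered carbinol. The fallback forms the C4–O bond by epoxide opening and closes the upper lactone afterwards. It sets out from 6. Methylation (MeI, K2CO3, DMF) gives methyl 6-iodo-3-methoxy-2,4-bis(methoxymethoxy)benzoate F3. Suzuki–Miyaura coupling with (E)-prop-1-enylboronic acid pinacol ester gives methyl 3-methoxy-2,4-bis(methoxymethoxy)-6-[(E)-prop-1-en-1-yl]benzoate F4. Shi epoxidation with the D-fructose-derived ketone gives methyl 3-methoxy-2,4-bis(methoxymethoxy)-6-[(2R,3R)-3-methyloxiran-2-yl]benzoate F5. The C6 phenoxide of 16 (Cs2CO3, DMF) should open the epoxide at the benzylic carbon with inversion to the hydroxy ester F6, whose alkoxide lactonises onto the methyl ester to give 17, where the route is rejoined. Attack at the benzylic carbon is not assured, since both epoxide carbons are secondary.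

3. Step 9 (cis reduction through the dione). What may go wrong: enolisation of the α-acyloxy ketone with erosion at C3, insufficient facial selectivity, or acyl migration in the alkoxide. The fallback avoids the ketone. It sets out from 12: the epimers are separated, the cis epimer being 14 itself. The trans epimer is inverted at C4 by Mitsunobu reaction with chloroacetic acid (PPh3, DIAD) to the cis ester (3R,4R)-7-methoxy-6,8-bis(methoxymethoxy)-3-methyl-1-oxoisochroman-4-yl chloroacetate F7. The chloroacetate is removed under neutral conditions (thiourea, NaHCO3, EtOH) to give 14, where the route is rejoined.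

**Further compounds**

F1 | step 7 | (S)-2-hydroxy-N-methoxy-N-methylpropanamide | C[C@H](O)C(=O)N(C)OC
F2 | step 7 | (R)-1-[methoxy(methyl)amino]-1-oxopropan-2-yl 6-iodo-3-methoxy-2,4-bis(methoxymethoxy)benzoate | C[C@@H](OC(=O)c1c(I)cc(OCOC)c(OC)c1OCOC)C(=O)N(C)OC
F3 | step 12 | methyl 6-iodo-3-methoxy-2,4-bis(methoxymethoxy)benzoate | COC(=O)c1c(I)cc(OCOC)c(OC)c1OCOC
F4 | step 12 | methyl 3-methoxy-2,4-bis(methoxymethoxy)-6-[(E)-prop-1-en-1-yl]benzoate | COC(=O)c1c(/C=C/C)cc(OCOC)c(OC)c1OCOC
F5 | step 12 | methyl 3-methoxy-2,4-bis(methoxymethoxy)-6-[(2R,3R)-3-methyloxiran-2-yl]benzoate | COC(=O)c1c([C@H]2O[C@@H]2C)cc(OCOC)c(OC)c1OCOC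
F6 | step 12 | methyl 6-[(1S,2R)-1-{[(3R,4R)-4-[(tert-butyldimethylsilyl)oxy]-8-hydroxy-7-methoxy-3-methyl-1-oxoisochroman-6-yl]oxy}-2-hydroxypropyl]-3-methoxy-2,4-bis(methoxymethoxy)benzoate | COC(=O)c1c([C@H](Oc2cc3c(c(O)c2OC)C(=O)O[C@H](C)[C@@H]3O[Si](C)(C)C(C)(C)C)[C@@H](C)O)cc(OCOC)c(OC)c1OCOC
F7 | step 9 | (3R,4R)-7-methoxy-6,8-bis(methoxymethoxy)-3-methyl-1-oxoisochroman-4-yl chloroacetate | COCOc1cc2c(c(OCOC)c1OC)C(=O)O[C@H](C)[C@@H]2OC(=O)CCl
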